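The earlier runs and the new flask are calculated for an exercise, noise included.

Replace the falling curve of c(starting material) by its mean, the halfway level m between charge and end, and read the earlier runs through it.

| setting | west | south-east | flask |
|---|---|---|---|
| starting material | 0.60 M | 2.4 M | 1.2 M |
| remark | run made earlier | run made earlier |  |
| time |  |  | 3.0 h |

| run | time / h | target / % | dormant form / % |
|---|---|---|---|
| west | 0.200 | 0.7 | 3.1 |
| west | 0.333 | 0.1 | 5.4 |
| west | 0.417 | 0.3 | 5.9 |
| west | 0.667 | 0.9 | 10.2 |
| west | 1.00 | 1.2 | 15.0 |
| west | 1.50 | 1.5 | 20.2 |
| west | 2.50 | 2.1 | 31.6 |
| south-east | 0.200 | 0.4 | 2.7 |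
| south-east | 0.333 | 0 | 4.3 |
| south-east | 0.417 | 1.0 | 6.4 |
| south-east | 0.667 | 1.0 | 9.2 |
| south-east | 1.00 | 0.7 | 13.8 |
| south-east | 1.50 | 1.6 | 19.7 |
| south-east | 2.50 | 1.3 | 29.2 |

(each reading ± 0.5 percentage points)
- a species is counted by the starting material in it: one homo dimer counts as two
- the analysis behind the earlier runs scatters by 0.5 percentage points, standard deviation
1. target present at 3.0 h, in percent of the starting material charged
2. dormant form present at 3.0 h, in percent of the starting material charged
3. starting material present at 3.0 h, in percent of the starting material charged
4. homo dimer present at 3.0 h, in percent of the starting material charged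

The first rung of the time ladder is the drain into target and dormant form. Together they reach 33.7 % in the west run and 30.5 % in the south-east run at 2.50 h. Counting no homo dimer, m gives a first constant of 0.162 h⁻¹. Homo dimer lowers m by 0.5 times its own share, so the ratio of target plus dormant form lost to homo dimer formed is 0.203.

The gap of 3.2 percentage points, give or take 1 point, therefore means about 16 points more homo dimer in the south-east run, give or take 4.9 points. A second-order share grows with c(starting material), which puts 5.26 % in the west run. Corrected, 0.805 is the west level and 0.167 h⁻¹ stands as the drain constant, target plus dormant form formed per hour per unit of m, an apparent first-order rate constant.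

Its half-life of 4.14 h is longer than the 3.0 h of this flask, and the mean costs 0.66 points against the exponential. On the next rung, homo dimer at 1.2 M and full level takes one charge per 15.4 h, slower than the drain.

Solving both drains together gives m = 0.755. This reckoning therefore expects target 2.36 %, dormant form 35.6 %, starting material 51.0 % and homo dimer 11.1 %. The forecast differs on the last two, with 2.6 %, 36 %, 55 % and 6.5 %, and says “The dimer estimate is the weakest”.

The flask gives target 1.85 %, dormant form 35.0 %, starting material 49.8 % and homo dimer 10.5 %, so starting material stands below the forecast.

    starting material ⇌ intermediate (K = 0.0400, k = 4.70 h⁻¹)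
    intermediate → target (k = 0.320 h⁻¹)
    2 starting material → homo dimer (k = 0.0290 M⁻¹ h⁻¹)
    target ⇌ isomer of the product (K = 0.960, k = 0.340 h⁻¹)
    starting material ⇌ dormant form (K = 17.0, k = 0.170 h⁻¹)

With the flask's own mean, k gives 37.5 % against 36.9 % found as target plus dormant form. The neighbouring flask holds 0.48 M of starting material and is read at the same time. There the same reckoning gives m = 0.780, target plus dormant form 39.2 %, homo dimer 4.75 % and starting material 56.1 %. That neighbouring flask holds target plus dormant form 38.4 %, homo dimer 4.54 % and starting material 54.0 %.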